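The complex with two exchanged passes the starting complex at a point we can reckon from the charges, if the two-exchanged complex holds two incoming ligands, the starting complex none, and any other form one. Leaving the starting form costs one ligand and the second exchange costs another. So ligand spent, counted in charges of complex, equals the fraction that has left the starting form plus the two-exchanged fraction, and the two fractions stand level when the ligand spent equals the complex charged.

| flask | starting complex | incoming ligand | remark | time |
|---|---|---|---|---|
| teal | 0.020 M | 0.014 M | run made earlier |  |
| ochre | 0.020 M | 0.062 M | run made earlier |  |
| Thursday's | 0.020 M | 0.0800 M |  | 1.5 h |
| Friday's | 0.020 M | 0.0240 M |  | 1.5 h |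
| Monday's | 0.020 M | 0.0600 M |  | 1.5 h |

| teal: time / min | teal: complex with one exchanged / % | ochre: time / min | ochre: complex with one exchanged / % |
|---|---|---|---|
| 8.00 | 15.5 | 20.0 | 13.3 |
| 15.0 | 15.3 | 40.0 | 10.1 |
| 25.0 | 13.2 | 50.0 | 10.2 |
| 50.0 | 11.4 | 80.0 | 5.8 |
| 90.0 | 7.7 | 90.0 | 7.1 |

(readings scatter by 1 percentage point)

1. which of these holds the largest part of the starting complex at the end of Thursday's (complex with one exchanged / complex with two exchanged / starting complex)
2. which of these holds the largest part of the starting complex at the end of Friday's (complex with one exchanged / complex with two exchanged / starting complex)
3. which of these holds the largest part of the starting complex at the end of Monday's (complex with one exchanged / complex with two exchanged / starting complex)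
4. amount of complex with one exchanged at the end of Friday's, in percent of the starting complex charged



On Friday's that level needs 83.3% of the ligand's own charge spent, the crossing share, which is complex charged over ligand charged. Thursday's needs 25.0% and Monday's 33.3%. In the teal run, where incoming ligand is the limiting reagent, the share is 143%, more than the whole of its charge.

But how much is spent by the end? The clock we can read is the fall of the one-exchanged complex, with a fade time, taken from the first and last readings, of 117 min in teal and 112 min in ochre, though ochre has 4.43 times the ligand. If Friday's ligand kept that clock, our estimate is that 53.6% of it is spent in 1.5 h. That ignores the early burst, since teal's first reading, taken over to Friday's, would already cost 12.9% of its ligand. Adding it gives 59.6%, still short of the crossing share. This clock belongs to a complex, not to the ligand, so the call is a doubtful one. The crossing shares of Thursday's and Monday's lie below this estimate, though it was made for Friday's, so we commit to two-exchanged on Thursday's and Monday's and starting complex on Friday's. For the one-exchanged complex on Friday's we take 7.40%, the mean of the last readings of teal and ochre.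

The forecast said complex with two exchanged for Thursday's, complex with two exchanged for Friday's and complex with two exchanged for Monday's, with 7.5% (5.5% to 10%) of one-exchanged complex on Friday's, the ligand balance being one that “only just bites”.

The flasks give complex with two exchanged for Thursday's, starting complex for Friday's and complex with two exchanged for Monday's, with 8.87% of one-exchanged complex on Friday's.

    starting complex + incoming ligand ⇌ leaving ligand + complex with one exchanged (K = 0.220, k = 0.0700 M⁻¹ s⁻¹)
    leaving ligand + complex with one exchanged → side product (k = 0.0550 M⁻¹ s⁻¹)
    complex with one exchanged + incoming ligand ⇌ leaving ligand + complex with two exchanged (K = 1.60, k = 0.0830 M⁻¹ s⁻¹)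

Friday's spent 62.1% of its ligand, below the crossing share of 83.3%. A neighbour like Friday's but charged with 0.096 M of incoming ligand has a crossing share of 20.8%. It spent 27.5%, and there two-exchanged, at 37.6%, stands above starting complex, at 5.46%.

The data come from a simulation on assumed constants.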